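The constants first: binding runs at 14 L mol⁻¹ s⁻¹, and the two first-order steps that lead back to free catalyst run at 25 s⁻¹ and 140 s⁻¹.

substrate 1.5 M (fed, over 20 s); free catalyst 1.0 mM; time 4.0 min; the fed solution adds 0.25 times the starting volume

    substrate + free catalyst → catalyst intermediate A (k1 = 14 L mol⁻¹ s⁻¹)
    catalyst intermediate A → catalyst intermediate B (k2 = 25 s⁻¹)
    catalyst intermediate B → free catalyst + product (k3 = 140 s⁻¹)
    2 catalyst intermediate B ⇌ resting dimer, settled at all times (K4 = 1500 L mol⁻¹)

- percent here means substrate units held: one resting dimer counts as two
- a step written with two of one species runs at k times the square of its concentration and takes two of it each time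
- amounts are per litre of the starting volume; all of the dose is in the solution fed
- run time (flask): 4.0 min

- part of the substrate gone at 4.0 min
- the product standing at 4.0 min, as a percentage of the substrate charged

A first-order step lasts on average the inverse of its constant, so a catalyst that has bound substrate stays away for the sum of the two inverses:

τ = 0.0471 s

Because that is far shorter than the run, I let the catalyst forms keep pace with the substrate, so one flow r passes every step and c_intermediate A + c_intermediate B = rτ. After the feed the flask holds 1.25 starting volumes, so c_start = 1.20 M and the catalyst, all forms counted, is c_cat = 0.800 mM. The catalyst balance then gives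

r = 14 L mol⁻¹ s⁻¹ · c_cat · c_substrate / (1 + c_substrate/K_M), with K_M = 1.52 M

This K_M, the Michaelis constant, is the substrate concentration at which half of the catalyst stands free. At c_start, c_intermediate B is 0.0536 mM, and the resting dimer then takes 1.08 % of the catalyst, hardly any, so I drop it.

The rate integrates in closed form:

ln(c_start/c_substrate) + (c_start − c_substrate)/K_M = θ

I count the whole dose as entering at mid-feed, 10.0 s, so θ = 2.58. With x the part of substrate left and a = c_start/K_M = 0.792, this reads x = exp(a(1 − x) − θ). Iterating from x = 0 gives 0.168, 0.147, 0.150. So I commit to 85.0 % for conv, and to the same for y_P, since the catalyst can hold 0.0667 % of the charge at most.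

The forecast gives 91 % and 91 %, above my figure, on catalyst that “mostly sits as free catalyst”.

The simulation gives 85.3 % and 85.3 %, against my 85.0 %.

In this flask at 1.47 min, free catalyst has a half-life of 0.072 s by the binding step, while substrate has 1.5 min, far longer. I hold the free share 1/(1 + c_substrate/K_M) against the flask: with 15 % of the substrate left at 4.00 min, K_M gives 89.6 %, and this flask holds 89.5 % of its catalyst as free catalyst. The neighbour flask read at 1.5 min has 56 % of its substrate left, so K_M gives 69.1 %, and free catalyst there stands at 68.7 %.

All constants were set for the occasion.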